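The runs are calculated with made-up constants.

Which way of bringing these charges together gives the highest selectivity, the share of links in links plus over-reaction product?

| flask | first end groups | second end groups | protic impurity | remark | time |
|---|---|---|---|---|---|
| epsilon | 0.050 M | 0.050 M | 0.025 M | run made earlier |  |
| alpha | 0.050 M | 0.025 M | 0.025 M | run made earlier |  |
| beta | 0.050 M | 0.10 M | 0.025 M | run made earlier |  |
| delta | 0.10 M | 0.050 M | 0.025 M | run made earlier |  |
| blue | 0.050 M | 0.0500 M | 0.0250 M | a single well-mixed tank run continuously and read at steady state, 30 h in it on average |  |
| teal | 0.050 M | 0.0500 M (fed, over 24.0 h) | 0.0250 M | all but second end groups at the start; second end groups goes in evenly over 24.0 h, the run ends at 30 h | 30 h |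
| ochre | 0.050 M (fed, over 24.0 h) | 0.0500 M | 0.0250 M | all but first end groups at the start; first end groups goes in evenly over 24.0 h, the run ends at 30 h | 30 h |
| red | 0.050 M | 0.0500 M | 0.0250 M | everything together in a closed stirred flask, run for 30 h | 30 h |

- epsilon (time / h: links / %, over-reaction product / %): 4.00: 85, 2; 8.00: 88, 1; 10.0: 85, 3; 15.0: 85, 0; 20.0: 85, 2
- alpha (time / h: links / %, over-reaction product / %): 5.00: 45, 0; 10.0: 46, 0; 15.0: 46, 0; 20.0: 46, 0; 25.0: 46, 2
- beta (time / h: links / %, over-reaction product / %): 2.00: 84, 13; 6.00: 73, 24; 12.0: 65, 38; 15.0: 61, 41; 25.0: 54, 44
- delta (time / h: links / %, over-reaction product / %): 2.00: 49, 1; 6.00: 47, 0; 12.0: 46, 2; 15.0: 47, 1; 25.0: 47, 0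

(standard deviation of a reading: 1.5 percentage points)

1. the set-up with the highest share of links in all that became links or over-reaction product, at the outlet or at the end ("none" if the first two lie within 2 percentage points) (blue / teal / ochre / red / none)
2. share of links in all that became links or over-reaction product, at the outlet or at the end, blue
3. share of links in all that became links or over-reaction product, at the outlet or at the end, teal
4. share of links in all that became links or over-reaction product, at the outlet or at the end, ochre
5. share of links in all that became links or over-reaction product, at the outlet or at the end, red

- percent here means first end groups units held: one self-condensation product counts as two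
- the stated concentrations are those of everything mixed, before any reaction; amounts are the same in each set-up
- the numbers in the tables scatter with a standard deviation of 1.5 percentage points
- reactions considered so far: 2 first end groups -> self-condensation product; first end groups + second end groups -> links + by-product; second end groups + protic impurity -> quenched reagent; second end groups + links -> over-reaction product
- the feed brings no volume worth counting
- the earlier runs were made in a closed, stirred flask

Take the second end groups charged, subtract the first end groups and the protic impurity charged, and divide by the first end groups charged. In beta this gives 50.0 %, and over-reaction product climbs to 44 % at 25.0 h. Your four set-ups share one value, −50.0 %, the surplus. Epsilon has that value too, and its readings give a share of 98.2 %. So I put red there.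

But does the impurity really take its whole charge? Perhaps not. Even if it took none in red, the surplus would rise only to 0 %, since the second end groups merely match the first.

The real doubt is self-condensation. In beta, links plus over-reaction product read 97.0 % at 2.00 h, so a small loss could hide in the scatter of 1.5 percentage points. There the first end groups met twice their amount of reagent. In teal they meet a trickle for 24.0 h. A first end group that has self-condensed no longer takes up reagent, so with the impurity still counted at its whole charge, teal's surplus turns positive past 50.0 % of them self-condensed. I can't put a figure on teal, but I place it below red. In ochre the second end groups start above the impurity, so early links meet spare reagent, and I place ochre below red too. Blue's tank keeps fresh reagent beside finished links, and I place blue below red as well. My choice is red.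

The forecast says none, with blue 95 %, teal 98 %, ochre 91 % and red 98 %, holding for teal that “the path matches batch”.

The flask gives red, with blue 92.3 %, teal 75.7 %, ochre 88.8 % and red 97.9 %.

    2 first end groups → self-condensation product (k = 5.13 /M/h)
    first end groups + second end groups → links + by-product (k = 157 /M/h)
    second end groups + protic impurity → quenched reagent (k = 19.1 /M/h)
    second end groups + links → over-reaction product (k = 2.08 /M/h)

By the over-reaction step alone, with the other concentrations as charged in red, links have a half-life of 6.7 h, short against the 30 h run. Teal's self-condensation product holds 67.2 % of the first end groups charged, which takes its surplus to 17.2 %, and its over-reaction product stands at 7.96 % after 30.0 h and 17.2 % after 300 h. A neighbour of red charged with 0.12 M of second end groups, its self-condensation product of 1.60 % counted as in teal, has a surplus of 91.6 %. Its over-reaction product reaches 71.2 %, and its unspent second end groups amount to 20.4 % of the first end groups charged.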